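**Retrosynthetic overview**

1. Numbering: C1 ketone, C2=C3 (methyl on C3), C4 and C11 the cyclobutane CH atoms on C3 and C1, C5 the cyclobutane CH on C6 (CMe2), C7 (isovalerate), C8, C9 (tiglate), C10 (C–CH3). Ring A is the enone ring C1–C2–C3–C4–C10–C11, ring B the cyclobutane C4–C5–C11–C10, ring C the seven-membered ring through C5–C6–C7–C8–C9–C10.
2. Feature: without ring A and the C7/C9 oxygens, the cage has a mirror plane containing C5, C10 and the C6–C9 bridge, which interchanges C4 and C11. Ring A is a 3-methylcyclohex-2-enone, the aldol-condensation retron of a heptane-2,6-dione whose acetyl groups sit on C4 and C11.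
3. Late disconnections: C7 ester (acylation); C9 tiglate and C7 carbinol (Evans–Tishchenko on a C9-hydroxy C7-ketone); C9–O (ligand-controlled β-borylation/oxidation of the ring C enone); ring A C2=C3 (enantiotopic-group-selective amine-catalysed aldol condensation of the meso 7,8-diacetylbicyclo[4.1.1]oct-4-en-3-one).
4. The meso diketone comes from an acetylcyclobutene by intramolecular Michael closure of C5–C6, dithiane unmasking and ketone dehydrogenation. The cyclobutene comes from a ketene/ethoxyethyne [2+2] adduct by carbonyl transposition, dithiane conjugate addition/enol triflation and Stille acetylation.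
5. Ring order: B (step 4), C (step 8), A (step 11). All material before the meso diketone is racemic and converges on that achiral compound.

Key step: step 11

Assumption: the sense of induction of the two catalyst-controlled steps (cinchona amine in step 11, diphosphine in step 12) is assigned by analogy with simpler substrates; should the opposite sense be found, the quinidine-derived pseudo-enantiomeric amine or the (S,S)-ligand would be used with no other change. Racemic intermediates are drawn as one enantiomer.

**Route**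

Step 1
Reactants: 1 3-methylbutan-2-one; 2 methyl 2-methylprop-2-enoate
Product: 4 methyl 2,6-dimethyl-5-oxoheptanoate (racemic), via pyrrolidine enamine 3 (not isolated)
Conditions: pyrrolidine, TsOH (cat.), toluene, reflux, Dean–Stark; then 2, 1,4-dioxane, 90 °C; then AcOH/NaOAc, H2O, rt
Reagents that add atoms: none
Why: Stork enamine Michael addition, in which the less substituted enamine of the methyl ketone adds through its CH2 terminus to the acrylate β-carbon and hydrolysis returns the ketone, so that C8–C9 is formed and the future C10 arises as a racemic centre, which is harmless because the route later converges on an achiral intermediate.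

Step 2
Reactants: 4 methyl 2,6-dimethyl-5-oxoheptanoate
Product: 5 methyl 2-methyl-4-[2-(propan-2-yl)-1,3-dioxolan-2-yl]butanoate (racemic)
Conditions: Me3SiOCH2CH2OSiMe3, Me3SiOTf (cat.), CH2Cl2, −78 to −20 °C; pyridine quench
Reagents that add atoms: 1,2-bis(trimethylsilyloxy)ethane, C[Si](C)(C)OCCO[Si](C)(C)C
Why: Silyl triflate-catalysed aprotic ketalisation masks the C7 ketone against the later ketene, hydride and organolithium steps without touching the methyl ester.

Step 3
Reactants: 5 methyl 2-methyl-4-[2-(propan-2-yl)-1,3-dioxolan-2-yl]butanoate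
Product: 6 sodium 2-methyl-4-[2-(propan-2-yl)-1,3-dioxolan-2-yl]butanoate (racemic)
Conditions: NaOH (1.0 equiv), MeOH/H2O, 40 °C; evaporate, dry azeotropically with toluene
Reagents that add atoms: sodium hydroxide, [Na+].[OH-]
Why: Saponification with exactly one equivalent of hydroxide should give the dry sodium carboxylate directly, so the acid-labile dioxolane never meets a free acid.

Step 4
Reactants: 6 sodium 2-methyl-4-[2-(propan-2-yl)-1,3-dioxolan-2-yl]butanoate; 7 ethoxyethyne
Product: 10 3-ethoxy-4-methyl-4-{2-[2-(propan-2-yl)-1,3-dioxolan-2-yl]ethyl}cyclobut-2-en-1-one (racemic), via acid chloride 8 (not isolated), via ketene 9 (not isolated)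
Conditions: (COCl)2 (1.0 equiv), pyridine (cat.), toluene, 0 °C to rt; then 7 (3 equiv), Et3N, Et2O, rt to 40 °C
Reagents that add atoms: none
Why: Oxalyl chloride converts the carboxylate into the acid chloride without liberating HCl, triethylamine dehydrochlorinates it to the disubstituted ketene, and a thermal ketene–alkyne [2+2] cycloaddition closes ring B with the polarity-matched regiochemistry (alkyne CH to the ketene carbonyl carbon, the ethoxy-bearing carbon to the ketene α-carbon), which makes C10 quaternary with its methyl group and the C9–C8 chain.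

Step 5
Reactants: 10 3-ethoxy-4-methyl-4-{2-[2-(propan-2-yl)-1,3-dioxolan-2-yl]ethyl}cyclobut-2-en-1-one
Product: 12 4-methyl-4-{2-[2-(propan-2-yl)-1,3-dioxolan-2-yl]ethyl}cyclobut-2-en-1-one (racemic), via cyclobutenol 11 (not isolated)
Conditions: LiAlH4 (0.3 equiv), Et2O, −20 °C; then 0.5 M aq. oxalic acid, Et2O, 0 °C
Reagents that add atoms: water, O
Why: Stork–Danheiser 1,3-carbonyl transposition, in which 1,2-reduction of the vinylogous ester gives the allylic alcohol and cold dilute acid hydrolyses its enol ether with loss of water to the 4,4-disubstituted cyclobutenone, a brief mild treatment that the dioxolane should survive.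

Step 6
Reactants: 12 4-methyl-4-{2-[2-(propan-2-yl)-1,3-dioxolan-2-yl]ethyl}cyclobut-2-en-1-one; 13 2-methyl-1,3-dithiane
Product: 16 4-methyl-3-(2-methyl-1,3-dithian-2-yl)-4-{2-[2-(propan-2-yl)-1,3-dioxolan-2-yl]ethyl}cyclobut-1-en-1-yl trifluoromethanesulfonate (racemic; C11 epimers), via lithiated dithiane 14 (not isolated), via lithium enolate 15 (not isolated)
Conditions: 13, n-BuLi, THF, −30 °C; HMPA (2 equiv), −78 °C; 12; then PhNTf2, −78 to 0 °C
Reagents that add atoms: N-phenylbis(trifluoromethanesulfonimide), O=S(=O)(N(c1ccccc1)S(=O)(=O)C(F)(F)F)C(F)(F)F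
Why: Conjugate addition of the dithiane acyl-anion equivalent, steered to the β-carbon by HMPA and by the strain released on saturating a cyclobutenone that has no enolisable hydrogen, installs the masked C11 acetyl group, and O-triflation of the regiodefined enolate fixes the double bond between the future C4 and C5; the C11 configuration is not controlled and need not be, since it equilibrates in step 8.

Step 7
Reactants: 16 4-methyl-3-(2-methyl-1,3-dithian-2-yl)-4-{2-[2-(propan-2-yl)-1,3-dioxolan-2-yl]ethyl}cyclobut-1-en-1-yl trifluoromethanesulfonate; 17 tributyl(1-ethoxyethenyl)stannane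
Product: 19 1-[4-methyl-3-(2-methyl-1,3-dithian-2-yl)-4-(4-methyl-3-oxopentyl)cyclobut-1-en-1-yl]ethan-1-one (racemic; C11 epimers), via dienol ether 18 (not isolated)
Conditions: Pd(PPh3)4 (5 mol%), CuI (10 mol%), LiCl, THF, 50 °C; then 1 M HCl, THF, rt
Reagents that add atoms: water, O
Why: Stille coupling of the cyclobutenyl triflate with the 1-ethoxyvinyl stannane, followed by aqueous acid hydrolysis of the enol ether and of the dioxolane, gives the acetylcyclobutene and frees the side-chain ketone in one operation, the dithiane being stable to dilute acid.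

Step 8
Reactants: 19 1-[4-methyl-3-(2-methyl-1,3-dithian-2-yl)-4-(4-methyl-3-oxopentyl)cyclobut-1-en-1-yl]ethan-1-one
Product: 20 7-acetyl-2,2,6-trimethyl-8-(2-methyl-1,3-dithian-2-yl)bicyclo[4.1.1]octan-3-one (racemic; dithianyl anti to the C2–C5 bridge; the acetyl epimer may accompany it)
Conditions: KOtBu (0.3 equiv), tBuOH/THF, 0.01 M, 0 °C to rt
Reagents that add atoms: none
Why: Intramolecular Michael addition in which, under equilibrating alkoxide conditions, the tertiary enolate of the isopropyl ketone (C6) adds to C5, the β-carbon of the strained cyclobutenyl ketone, closing ring C as a bicyclo[4.1.1]octane; the tether forces C6 and C9 onto the same face of ring B, the C8 enolate cannot reach C5 without folding the planar cyclobutene into a bicyclo[2.1.1]hexane, C11 equilibrates through the dienolate before closure, and C4 is protonated to an epimer mixture that is corrected in step 11.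

Step 9
Reactants: 20 7-acetyl-2,2,6-trimethyl-8-(2-methyl-1,3-dithian-2-yl)bicyclo[4.1.1]octan-3-one
Product: 21 7,8-diacetyl-2,2,6-trimethylbicyclo[4.1.1]octan-3-one (acetyl epimers; the isomer with both acetyls anti to the C2–C5 bridge is meso)
Conditions: MeI, CaCO3, MeCN/H2O (9:1), 45 °C
Reagents that add atoms: water, O
Why: Alkylative hydrolysis of the dithiane (S-methylation, then hydrolysis of the sulfonium salt buffered by CaCO3) unmasks the second acetyl group under neutral conditions that leave the other two ketones alone.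

Step 10
Reactants: 21 7,8-diacetyl-2,2,6-trimethylbicyclo[4.1.1]octan-3-one
Product: 22 7,8-diacetyl-2,2,6-trimethylbicyclo[4.1.1]oct-4-en-3-one (meso when both acetyls are anti to the enone bridge; acetyl epimers interconvert in step 11)
Conditions: 2-iodoxybenzoic acid (IBX, 2.5 equiv), DMSO/fluorobenzene, 70 °C
Reagents that add atoms: none
Why: IBX-mediated ketone dehydrogenation through the enol can desaturate only the C7 ketone (C8–C9), because C6 is quaternary and desaturating either acetyl group would place a double bond at a bridgehead of the cyclobutane, so the bridge enone of the meso precursor should result.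

Step 11
Reactants: 22 7,8-diacetyl-2,2,6-trimethylbicyclo[4.1.1]oct-4-en-3-one
Product: 24 (4R,5S,10R,11R)-longipina-2,8-diene-1,7-dione, via ketol 23 (not isolated)
Conditions: 9-amino(9-deoxy)epi-quinine (20 mol%), AcOH (60 mol%), toluene, 25 to 45 °C
Reagents that add atoms: none
Why: The chiral primary amine condenses with one of the two enantiotopic acetyl groups to an enamine whose methylene carbon (C2) adds to the carbonyl carbon of the other acetyl group (C3) in a 6-enolexo-exo-trig aldol closure across the C4···C11 diagonal of ring B, and loss of water from the ketol gives the C2=C3 bond and ring A; this is the amine-catalysed intramolecular aldol condensation known for 4-substituted heptane-2,6-diones. Because 22 is achiral, the choice of the nucleophilic acetyl group by the cinchona amine–acid pair is the only stereo-determining event and fixes C4, C5, C10 and C11 together, their relative configuration being already locked in the cage. The step needs group selectivity between the two acetyls (catalyst control), diastereoconvergence (acetyl epimers at C4 and C11 interconvert through enamine or enol, and only the pair anti to ring C is within bonding distance) and chemoselectivity against ring C, which is secured because C6 and C10 are quaternary and the bridge enone therefore has no enolisable position. Dehydration should make the closure irreversible and so pay for the added strain of the bicyclo[3.1.1]heptenone.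

Step 12
Reactants: 24 (4R,5S,10R,11R)-longipina-2,8-diene-1,7-dione
Product: 25 (4R,5S,9R,10R,11R)-9-(4,4,5,5-tetramethyl-1,3,2-dioxaborolan-2-yl)longipin-2-ene-1,7-dione
Conditions: CuCl (5 mol%), NaOtBu (10 mol%), (R,R)-2,3-bis(tert-butylmethylphosphino)quinoxaline (6 mol%), B2pin2 (1.1 equiv), MeOH (2 equiv), THF, 0 °C
Reagents that add atoms: bis(pinacolato)diboron, CC1(C)OB(OC1(C)C)B1OC(C)(C)C(C)(C)O1
Why: Copper-catalysed conjugate borylation in which the boryl–copper species adds to C9, the only β-monosubstituted enone terminus (the ring A enone is β,β-disubstituted and shielded by the cage); since C4–H and C11–H flank C9 almost symmetrically, the face is chosen by the chiral diphosphine, boron being delivered to the face turned toward C11 to set C9.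

Step 13
Reactants: 25 (4R,5S,9R,10R,11R)-9-(4,4,5,5-tetramethyl-1,3,2-dioxaborolan-2-yl)longipin-2-ene-1,7-dione
Product: 26 (4R,5S,9R,10R,11R)-9-hydroxylongipin-2-ene-1,7-dione
Conditions: NaBO3·4H2O, THF/H2O, rt
Reagents that add atoms: sodium perborate tetrahydrate, [Na+].[Na+].O[B-]1(O)OO[B-](O)(O)OO1
Why: Perborate oxidation of the C–B bond proceeds with retention and is mild enough not to eliminate the resulting β-hydroxy ketone back to the enone.

Step 14
Reactants: 26 (4R,5S,9R,10R,11R)-9-hydroxylongipin-2-ene-1,7-dione; 27 (E)-2-methylbut-2-enal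
Product: 29 (4R,5S,7R,9R,10R,11R)-7-hydroxy-1-oxolongipin-2-en-9-yl (E)-2-methylbut-2-enoate, via hemiacetal 28 (not isolated)
Conditions: SmI2 (0.3 equiv), 27 (6 equiv), THF, −10 °C, dark
Reagents that add atoms: none
Why: Evans–Tishchenko reduction in which the C9 hydroxyl adds to the aldehyde to give a samarium-bound hemiacetal that delivers its hydride intramolecularly to C7 on the face carrying O9, so the C7 hydroxyl should appear trans (1,3-anti) to O9 while the C9 oxygen leaves as the tiglate with its (E)-double bond untouched, an excess of the conjugated aldehyde compensating for its slower hydride transfer.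

Step 15
Reactants: 29 (4R,5S,7R,9R,10R,11R)-7-hydroxy-1-oxolongipin-2-en-9-yl (E)-2-methylbut-2-enoate; 30 3-methylbutanoyl chloride
Product: 31 (4R,5S,7R,9R,10R,11R)-7-(3-methylbutanoyloxy)-1-oxolongipin-2-en-9-yl (E)-2-methylbut-2-enoate (target)
Conditions: pyridine, 4-(dimethylamino)pyridine (0.2 equiv), CH2Cl2, 0 °C to rt
Reagents that add atoms: none
Why: Nucleophile-catalysed acylation of the remaining hindered secondary alcohol should give the isovalerate without touching any stereocentre or the tiglate.

**Compound list**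

1 | 3-methylbutan-2-one | CC(C)C(C)=O | starting material
2 | methyl 2-methylprop-2-enoate (methyl methacrylate) | COC(=O)C(C)=C | starting material
3 | 1-(3-methylbut-1-en-2-yl)pyrrolidine | C=C(N1CCCC1)C(C)C | intermediate (not isolated)
4 | methyl 2,6-dimethyl-5-oxoheptanoate (racemic) | COC(=O)C(C)CCC(=O)C(C)C | intermediate
5 | methyl 2-methyl-4-[2-(propan-2-yl)-1,3-dioxolan-2-yl]butanoate (racemic) | COC(=O)C(C)CCC1(C(C)C)OCCO1 | intermediate
6 | sodium 2-methyl-4-[2-(propan-2-yl)-1,3-dioxolan-2-yl]butanoate (racemic) | [Na+].[O-]C(=O)C(C)CCC1(C(C)C)OCCO1 | intermediate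
7 | ethoxyethyne | CCOC#C | starting material
8 | 2-methyl-4-[2-(propan-2-yl)-1,3-dioxolan-2-yl]butanoyl chloride | CC(CCC1(C(C)C)OCCO1)C(Cl)=O | intermediate (not isolated)
9 | 2-methyl-4-[2-(propan-2-yl)-1,3-dioxolan-2-yl]but-1-en-1-one (ketene) | CC(CCC1(C(C)C)OCCO1)=C=O | intermediate (not isolated)
10 | 3-ethoxy-4-methyl-4-{2-[2-(propan-2-yl)-1,3-dioxolan-2-yl]ethyl}cyclobut-2-en-1-one (racemic) | CCOC1=CC(=O)C1(C)CCC2(C(C)C)OCCO2 | intermediate
11 | 3-ethoxy-4-methyl-4-{2-[2-(propan-2-yl)-1,3-dioxolan-2-yl]ethyl}cyclobut-2-en-1-ol | CCOC1=CC(O)C1(C)CCC2(C(C)C)OCCO2 | intermediate (not isolated)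
12 | 4-methyl-4-{2-[2-(propan-2-yl)-1,3-dioxolan-2-yl]ethyl}cyclobut-2-en-1-one (racemic) | O=C1C=CC1(C)CCC2(C(C)C)OCCO2 | intermediate
13 | 2-methyl-1,3-dithiane | CC1SCCCS1 | starting material
14 | 2-lithio-2-methyl-1,3-dithiane | [Li]C1(C)SCCCS1 | intermediate (not isolated)
15 | lithium 4-methyl-3-(2-methyl-1,3-dithian-2-yl)-4-{2-[2-(propan-2-yl)-1,3-dioxolan-2-yl]ethyl}cyclobut-1-en-1-olate | [Li]OC1=CC(C2(C)SCCCS2)C1(C)CCC3(C(C)C)OCCO3 | intermediate (not isolated)
16 | 4-methyl-3-(2-methyl-1,3-dithian-2-yl)-4-{2-[2-(propan-2-yl)-1,3-dioxolan-2-yl]ethyl}cyclobut-1-en-1-yl trifluoromethanesulfonate (racemic; drawn with the dithianyl trans to the side chain, its C11 epimer also present) | FC(F)(F)S(=O)(=O)OC1=C[C@@H](C2(C)SCCCS2)[C@]1(C)CCC3(C(C)C)OCCO3 | intermediate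
17 | tributyl(1-ethoxyethenyl)stannane | CCCC[Sn](CCCC)(CCCC)C(=C)OCC | starting material
18 | 2-{2-[3-(1-ethoxyethenyl)-1-methyl-4-(2-methyl-1,3-dithian-2-yl)cyclobut-2-en-1-yl]ethyl}-2-(propan-2-yl)-1,3-dioxolane (racemic) | CCOC(=C)C1=C[C@@H](C2(C)SCCCS2)[C@]1(C)CCC3(C(C)C)OCCO3 | intermediate (not isolated)
19 | 1-[4-methyl-3-(2-methyl-1,3-dithian-2-yl)-4-(4-methyl-3-oxopentyl)cyclobut-1-en-1-yl]ethan-1-one (racemic; drawn with the dithianyl trans to the side chain, its C11 epimer also present) | CC(=O)C1=C[C@@H](C2(C)SCCCS2)[C@]1(C)CCC(=O)C(C)C | intermediate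
20 | 7-acetyl-2,2,6-trimethyl-8-(2-methyl-1,3-dithian-2-yl)bicyclo[4.1.1]octan-3-one (racemic; both one-carbon-bridge substituents drawn anti to the C2–C5 bridge) | C1CC(=O)C(C)(C)[C@@H]2[C@@H](C3(C)SCCCS3)[C@@]1(C)[C@H]2C(C)=O | intermediate
21 | 7,8-diacetyl-2,2,6-trimethylbicyclo[4.1.1]octan-3-one (meso isomer drawn, both acetyls anti to the C2–C5 bridge) | C1CC(=O)C(C)(C)[C@@H]2[C@@H](C(C)=O)[C@@]1(C)[C@H]2C(C)=O | intermediate
22 | 7,8-diacetyl-2,2,6-trimethylbicyclo[4.1.1]oct-4-en-3-one (meso; both acetyls anti to the enone bridge) | C1=CC(=O)C(C)(C)[C@@H]2[C@@H](C(C)=O)[C@@]1(C)[C@H]2C(C)=O | intermediate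
23 | 3-hydroxylongipin-8-ene-1,7-dione (ring A ketol; cage configured as in 24, C3 configuration immaterial) | C1=CC(=O)C(C)(C)[C@@H]2[C@H]3C(=O)CC(C)(O)[C@@H]2[C@]31C | intermediate (not isolated)
24 | (4R,5S,10R,11R)-longipina-2,8-diene-1,7-dione [2,6,6,9-tetramethyltricyclo[5.4.0.0^2,8]undeca-3,9-diene-5,11-dione] | C1=CC(=O)C(C)(C)[C@@H]2[C@H]3C(=O)C=C(C)[C@@H]2[C@]31C | intermediate
25 | (4R,5S,9R,10R,11R)-9-(4,4,5,5-tetramethyl-1,3,2-dioxaborolan-2-yl)longipin-2-ene-1,7-dione | CC1(C)OB(OC1(C)C)[C@@H]2CC(=O)C(C)(C)[C@@H]3[C@H]4C(=O)C=C(C)[C@@H]3[C@]42C | intermediate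
26 | (4R,5S,9R,10R,11R)-9-hydroxylongipin-2-ene-1,7-dione | O[C@@H]1CC(=O)C(C)(C)[C@@H]2[C@H]3C(=O)C=C(C)[C@@H]2[C@]31C | intermediate
27 | (E)-2-methylbut-2-enal | C/C=C(\C)C=O | starting material
28 | 9-O-[(E)-1-hydroxy-2-methylbut-2-enyl] hemiacetal of 26 | C/C=C(\C)C(O)O[C@@H]1CC(=O)C(C)(C)[C@@H]2[C@H]3C(=O)C=C(C)[C@@H]2[C@]31C | intermediate (not isolated)
29 | (4R,5S,7R,9R,10R,11R)-7-hydroxy-1-oxolongipin-2-en-9-yl (E)-2-methylbut-2-enoate | C/C=C(\C)C(=O)O[C@@H]1C[C@@H](O)C(C)(C)[C@@H]2[C@H]3C(=O)C=C(C)[C@@H]2[C@]31C | intermediate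
30 | 3-methylbutanoyl chloride | CC(C)CC(Cl)=O | starting material
31 | (4R,5S,7R,9R,10R,11R)-7-(3-methylbutanoyloxy)-1-oxolongipin-2-en-9-yl (E)-2-methylbut-2-enoate [(1R,2R,3R,5R,7S,8R)-2,6,6,9-tetramethyl-5-(3-methylbutanoyloxy)-11-oxotricyclo[5.4.0.0^2,8]undec-9-en-3-yl (E)-2-methylbut-2-enoate] | C/C=C(\C)C(=O)O[C@@H]1C[C@@H](OC(=O)CC(C)C)C(C)(C)[C@@H]2[C@H]3C(=O)C=C(C)[C@@H]2[C@]31C | target

**Step count and risks**

Total step count: 15. Longest linear sequence: 15 steps (from 1).

The three steps most likely to fail: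

Step 11 (key step). The closure must build a bicyclo[3.1.1]heptenone on a cyclobutane, so it may be slow. If it is, the acetyl epimers that are syn to ring C may add to C9 or C7 of the bridge enone instead, and discrimination between the two acetyl groups may be poor. The fallback sets out from 22. Enantiotopic-group-selective deprotonation with the C2-symmetric chiral base lithium bis(1-phenylethyl)amide (one enantiomer, of the sense that leads to 24) in the presence of Me3SiCl (THF, −100 °C) should give the mono silyl enol ether 7-acetyl-2,2,6-trimethyl-8-[1-(trimethylsilyloxy)ethenyl]bicyclo[4.1.1]oct-4-en-3-one F1. An intramolecular Mukaiyama aldol addition (TiCl4, CH2Cl2, −78 °C) would then give ketol 23, and acid-catalysed dehydration (TsOH, toluene) comes back to the route at 24.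

Step 8. The seven-membered bridging Michael closure may be outrun by proton transfer to the dienolate of the acetylcyclobutene, by aldol condensation between the side-chain ketone and an acetyl group, or by intermolecular addition. The fallback sets out from 19. Me3SiI with (Me3Si)2NH (CH2Cl2, −20 °C) should give, under thermodynamic control, the more substituted silyl enol ether 1-[4-methyl-3-(2-methyl-1,3-dithian-2-yl)-4-{4-methyl-3-[(trimethylsilyl)oxy]pent-3-en-1-yl}cyclobut-1-en-1-yl]ethan-1-one F2. Silyl activation of the cyclobutenyl ketone (Me3SiI present, or added Me3SiOTf) would then drive an intramolecular Mukaiyama–Michael addition to the bicyclic silyl enol ether 2,2,6-trimethyl-8-(2-methyl-1,3-dithian-2-yl)-7-{1-[(trimethylsilyl)oxy]ethylidene}bicyclo[4.1.1]octan-3-one F3, and aqueous acid work-up comes back to the route at 20.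

Step 6. The tertiary dithiane anion may attack the carbonyl group instead of the neopentyl β-carbon, or add too slowly. The fallback sets out from 10. The lithiated dithiane 14 is added to the carbonyl group of the vinylogous ester (THF, −78 °C, no HMPA) to give 3-ethoxy-4-methyl-1-(2-methyl-1,3-dithian-2-yl)-4-{2-[2-(propan-2-yl)-1,3-dioxolan-2-yl]ethyl}cyclobut-2-en-1-ol F4. Cold dilute acid then effects the Stork–Danheiser transposition to 4-methyl-3-(2-methyl-1,3-dithian-2-yl)-4-{2-[2-(propan-2-yl)-1,3-dioxolan-2-yl]ethyl}cyclobut-2-en-1-one F5. RhCl(PPh3)3-catalysed 1,4-hydrosilylation with Et3SiH should give triethyl{[4-methyl-3-(2-methyl-1,3-dithian-2-yl)-4-{2-[2-(propan-2-yl)-1,3-dioxolan-2-yl]ethyl}cyclobut-1-en-1-yl]oxy}silane F6. Cleavage with MeLi and trapping of the resulting lithium enolate 15 with PhNTf2 comes back to the route at 16.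

Further compounds
F1 | step 11 | 7-acetyl-2,2,6-trimethyl-8-[1-(trimethylsilyloxy)ethenyl]bicyclo[4.1.1]oct-4-en-3-one | C1=CC(=O)C(C)(C)[C@@H]2[C@@H](C(=C)O[Si](C)(C)C)[C@@]1(C)[C@H]2C(C)=O
F2 | step 8 | 1-[4-methyl-3-(2-methyl-1,3-dithian-2-yl)-4-{4-methyl-3-[(trimethylsilyl)oxy]pent-3-en-1-yl}cyclobut-1-en-1-yl]ethan-1-one | CC(=O)C1=C[C@@H](C2(C)SCCCS2)[C@]1(C)CCC(O[Si](C)(C)C)=C(C)C
F3 | step 8 | 2,2,6-trimethyl-8-(2-methyl-1,3-dithian-2-yl)-7-{1-[(trimethylsilyl)oxy]ethylidene}bicyclo[4.1.1]octan-3-one | C1CC(=O)C(C)(C)[C@@H]2[C@@H](C3(C)SCCCS3)[C@@]1(C)C2=C(C)O[Si](C)(C)C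
F4 | step 6 | 3-ethoxy-4-methyl-1-(2-methyl-1,3-dithian-2-yl)-4-{2-[2-(propan-2-yl)-1,3-dioxolan-2-yl]ethyl}cyclobut-2-en-1-ol | CCOC1=CC(O)(C2(C)SCCCS2)C1(C)CCC3(C(C)C)OCCO3
F5 | step 6 | 4-methyl-3-(2-methyl-1,3-dithian-2-yl)-4-{2-[2-(propan-2-yl)-1,3-dioxolan-2-yl]ethyl}cyclobut-2-en-1-one | O=C1C=C(C2(C)SCCCS2)C1(C)CCC3(C(C)C)OCCO3
F6 | step 6 | triethyl{[4-methyl-3-(2-methyl-1,3-dithian-2-yl)-4-{2-[2-(propan-2-yl)-1,3-dioxolan-2-yl]ethyl}cyclobut-1-en-1-yl]oxy}silane | CC[Si](CC)(CC)OC1=C[C@@H](C2(C)SCCCS2)[C@]1(C)CCC3(C(C)C)OCCO3
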